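The plan opens the pyranone ring of the 4-arylcoumarin at two bonds, C4–C1' and O1–C2. It exploits the fact that C4, which in the target is wedged between the C1'–C6' dimethoxyphenyl ring and the peri C5 methoxy group of ring A, can be arylated while it is still an unhindered sp carbon. A copper-catalysed syn-hydroarylation of an aryl propiolate with 3,4-dimethoxyphenylboronic acid forms C4–C1' and places ring A cis to the ester; acid then frees the C8a and C8 oxygens and the lactone closes in the same flask. The precursor is methyl 3-[2,3-bis(methoxymethoxy)-4,6-dimethoxyphenyl]propiolate, reached from 2-hydroxy-4,6-dimethoxybenzaldehyde by Dakin oxidation, MOM-directed ortho-formylation and Corey–Fuchs homologation.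

Key step: step 6

Remark: coumarin locants (O1, C2, C3, C4, C4a, C5 to C8, C8a, primed locants for the 4-aryl ring) are used for the target. The two free ring positions of bis-MOM ether 4 are near-equivalent toward electrophiles, so the carbon substituent is introduced by MOM-directed lithiation and not by electrophilic halogenation.

Step 1
Reactants: 1 2-hydroxy-4,6-dimethoxybenzaldehyde
Product: 3 3,5-dimethoxybenzene-1,2-diol (3,5-dimethoxycatechol), via aryl formate 2 (not isolated)
Conditions: 30% aq H2O2 (1.3 equiv), aq NaOH, THF/H2O, 0 °C to rt, argon; then Na2S2O3, 1 M HCl; crude catechol used directly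
Reagents that add atoms: hydrogen peroxide, OO
Why: Dakin oxidation, in which hydroperoxide adds to the aldehyde, the electron-rich ortho-hydroxyaryl group migrates to oxygen and the resulting formate 2 is hydrolysed by the base, while exclusion of air and a reductive quench should protect the oxidation-prone catechol.

Step 2
Reactants: 3 3,5-dimethoxybenzene-1,2-diol
Product: 4 1,5-dimethoxy-2,3-bis(methoxymethoxy)benzene
Conditions: MOMCl (3 equiv), i-Pr2NEt (4 equiv), CH2Cl2, 0 °C to rt
Reagents that add atoms: chloromethyl methyl ether, COCCl
Why: Williamson-type O-alkylation of both phenols by the reactive alpha-chloro ether under amine base, which masks the acidic hydroxyl groups for the organolithium steps and installs the ortho-directing acetal needed in step 3.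

Step 3
Reactants: 4 1,5-dimethoxy-2,3-bis(methoxymethoxy)benzene
Product: 6 2,3-bis(methoxymethoxy)-4,6-dimethoxybenzaldehyde, via aryllithium 5 (not isolated)
Conditions: n-BuLi (1.2 equiv), THF, 0 °C; then DMF (3 equiv), 0 °C to rt; aq NH4Cl
Reagents that add atoms: N,N-dimethylformamide, CN(C)C=O
Why: Directed ortho-metalation followed by formylation, in which C4–H of 4 is the only ring hydrogen ortho to a MOM ether and is also flanked by the C5 methoxy group, so chelation of n-BuLi by the acetal oxygens should deliver the base there in preference to C6–H between the two weaker methoxy directors, and aryllithium 5 is then trapped by DMF.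

Step 4
Reactants: 6 2,3-bis(methoxymethoxy)-4,6-dimethoxybenzaldehyde
Product: 7 1-(2,2-dibromoethenyl)-2,3-bis(methoxymethoxy)-4,6-dimethoxybenzene
Conditions: CBr4 (2 equiv), PPh3 (4 equiv), Et3N (2 equiv, buffer), CH2Cl2, 0 °C
Reagents that add atoms: carbon tetrabromide, BrC(Br)(Br)Br
Why: Ramirez dibromo-olefination (first stage of the Corey–Fuchs sequence), a Wittig reaction of Ph3P=CBr2 that tolerates benzaldehydes with two ortho substituents, with Et3N scavenging traces of HBr so that the MOM acetals should survive.

Step 5
Reactants: 7 1-(2,2-dibromoethenyl)-2,3-bis(methoxymethoxy)-4,6-dimethoxybenzene; 8 methyl chloroformate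
Product: 10 methyl 3-[2,3-bis(methoxymethoxy)-4,6-dimethoxyphenyl]prop-2-ynoate, via lithium acetylide 9 (not isolated)
Conditions: n-BuLi (2.2 equiv), THF, −78 °C; then 8 (1.5 equiv), −78 to 0 °C; aq NH4Cl
Reagents that add atoms: none
Why: Second stage of the Corey–Fuchs alkyne synthesis with electrophilic trapping, in which bromine–lithium exchange and a Fritsch–Buttenberg–Wiechell-type shift with loss of bromide give lithium acetylide 9, which is C-acylated by the chloroformate at low temperature while the aryl ethers and acetals are inert to the base.

Step 6
Reactants: 10 methyl 3-[2,3-bis(methoxymethoxy)-4,6-dimethoxyphenyl]prop-2-ynoate; 11 (3,4-dimethoxyphenyl)boronic acid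
Product: 14 4-(3,4-dimethoxyphenyl)-8-hydroxy-5,7-dimethoxy-2H-chromen-2-one (the target), via MOM-protected Z-acrylate 12 (not isolated), via free catechol Z-acrylate 13 (not isolated)
Conditions: CuOAc (5 mol %), 11 (2 equiv), degassed MeOH, 25–30 °C, argon; then 3 M aq HCl added to the same flask, 50 °C
Reagents that add atoms: none
Why: Boronic acid 11 transmetalates to the monovalent copper methoxide or acetate, and the resulting arylcopper adds syn across the polarised triple bond of 10 with the aryl group on the beta carbon (the future C4) and copper on the alpha carbon; methanol then protonates the alkenylcopper with retention, giving Z-acrylate 12 and returning the catalyst. The closest known reaction type is the copper-catalysed hydroarylation of ortho-(methoxymethoxy)aryl propiolates with arylboronic acids in methanol, followed by acid-induced lactonisation to 4-arylcoumarins. Acid then cleaves both MOM acetals, and in 13 the phenol oxygen that becomes O1, held cis to the ester by the syn addition, closes the pyranone ring by 6-exo-trig acyl substitution (O1–C2) with loss of methanol. No stereocentre is formed; the only stereochemical element is the transient Z alkene geometry, set by the concerted carbocupration and the fast protonolysis in the protic solvent. The step needs beta-regioselective arylation, which the ester polarisation of the ynoate secures, and lactonisation through the C8a oxygen and not the C8 oxygen, which ring size secures (six-membered against seven-membered). Because the carbon being arylated is linear, the dimethoxyphenyl group can be delivered beside the two ortho substituents of ring A, a crowding that would hamper the same bond formation on a finished coumarin.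

Compound list
1 | 2-hydroxy-4,6-dimethoxybenzaldehyde | COc1cc(O)c(C=O)c(OC)c1 | starting material
2 | 2-hydroxy-4,6-dimethoxyphenyl formate | COc1cc(O)c(OC=O)c(OC)c1 | intermediate (not isolated)
3 | 3,5-dimethoxybenzene-1,2-diol (3,5-dimethoxycatechol) | COc1cc(O)c(O)c(OC)c1 | intermediate
4 | 1,5-dimethoxy-2,3-bis(methoxymethoxy)benzene | COCOc1cc(OC)cc(OC)c1OCOC | intermediate
5 | [2,3-bis(methoxymethoxy)-4,6-dimethoxyphenyl]lithium | [Li]c1c(OC)cc(OC)c(OCOC)c1OCOC | intermediate (not isolated)
6 | 2,3-bis(methoxymethoxy)-4,6-dimethoxybenzaldehyde | COCOc1c(OC)cc(OC)c(C=O)c1OCOC | intermediate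
7 | 1-(2,2-dibromoethenyl)-2,3-bis(methoxymethoxy)-4,6-dimethoxybenzene | COCOc1c(OC)cc(OC)c(C=C(Br)Br)c1OCOC | intermediate
8 | methyl chloroformate | COC(=O)Cl | starting material
9 | {[2,3-bis(methoxymethoxy)-4,6-dimethoxyphenyl]ethynyl}lithium | [Li]C#Cc1c(OC)cc(OC)c(OCOC)c1OCOC | intermediate (not isolated)
10 | methyl 3-[2,3-bis(methoxymethoxy)-4,6-dimethoxyphenyl]prop-2-ynoate | COCOc1c(OC)cc(OC)c(C#CC(=O)OC)c1OCOC | intermediate
11 | (3,4-dimethoxyphenyl)boronic acid | COc1ccc(B(O)O)cc1OC | starting material
12 | methyl (2Z)-3-[2,3-bis(methoxymethoxy)-4,6-dimethoxyphenyl]-3-(3,4-dimethoxyphenyl)prop-2-enoate | COC(=O)/C=C(/c1ccc(OC)c(OC)c1)c1c(OC)cc(OC)c(OCOC)c1OCOC | intermediate (not isolated)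
13 | methyl (2Z)-3-(2,3-dihydroxy-4,6-dimethoxyphenyl)-3-(3,4-dimethoxyphenyl)prop-2-enoate | COC(=O)/C=C(/c1ccc(OC)c(OC)c1)c1c(OC)cc(OC)c(O)c1O | intermediate (not isolated)
14 | 4-(3,4-dimethoxyphenyl)-8-hydroxy-5,7-dimethoxy-2H-chromen-2-one (8-hydroxy-5,7,3',4'-tetramethoxy-4-phenylcoumarin) | COc1ccc(-c2cc(=O)oc3c(O)c(OC)cc(OC)c23)cc1OC | target

Total step count: 6. Longest linear sequence: 6 steps (1 to 14); compounds 8 and 11 are purchased.

Steps most likely to fail

Step 6. The carbocupration may stall at the alkyne carbon that carries the doubly ortho-substituted ring A while protodeboronation consumes the electron-rich boronic acid. The alkenylcopper may also isomerise through its allenoate form before protonation, leaving the ester trans to ring A and unable to lactonise. The fallback is a Pechmann condensation that sets out from catechol 3 and comes back to the route at target 14. Catechol 3 would be condensed with commercial ethyl 3-(3,4-dimethoxyphenyl)-3-oxopropanoate in CF3CO2H at rt to 60 °C. Transesterification, ring hydroxyalkylation and dehydration then build the pyranone ring. C6 of 3 is the only ring CH ortho to a hydroxyl group, so the only coumarin that can form is 14. This fallback makes no new compound (F0).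

Step 3. Regiocontrol of the deprotonation may be lost, with metalation between the two methoxy groups at C6 of 4 competing with the MOM-directed site, or the metalation may be incomplete. The fallback is a phenol-directed ortho-formylation that sets out from 3 and comes back at 6. Catechol 3 would be treated with MgCl2, Et3N and paraformaldehyde in MeCN at reflux (Casnati–Skattebøl conditions). The magnesium phenoxide delivers formaldehyde only to a carbon ortho to a hydroxyl group, and C6 of 3 is the only such CH, so the product should be 2,3-dihydroxy-4,6-dimethoxybenzaldehyde F1. Bis-MOM protection of F1 (MOMCl, i-Pr2NEt, CH2Cl2) then gives 6.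

Step 1. Alkaline peroxide or air may over-oxidise the very electron-rich catechol, through the ortho-quinone to ring-cleaved material. The fallback never exposes a free catechol; it sets out from 1 and comes back at 4. Aldehyde 1 would be protected (MOMCl, i-Pr2NEt, CH2Cl2) as 2,4-dimethoxy-6-(methoxymethoxy)benzaldehyde F2. Baeyer–Villiger oxidation of F2 with mCPBA in NaHCO3-buffered CH2Cl2 should give 2,4-dimethoxy-6-(methoxymethoxy)phenyl formate F3. Methanolysis of F3 (K2CO3, MeOH, rt) gives 2,4-dimethoxy-6-(methoxymethoxy)phenol F4, and a second MOM protection of F4 (MOMCl, i-Pr2NEt, CH2Cl2) gives 4.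

Further compounds
F0 | step 6 | none | none
F1 | step 3 | 2,3-dihydroxy-4,6-dimethoxybenzaldehyde | COc1cc(OC)c(C=O)c(O)c1O
F2 | step 1 | 2,4-dimethoxy-6-(methoxymethoxy)benzaldehyde | COCOc1cc(OC)cc(OC)c1C=O
F3 | step 1 | 2,4-dimethoxy-6-(methoxymethoxy)phenyl formate | COCOc1cc(OC)cc(OC)c1OC=O
F4 | step 1 | 2,4-dimethoxy-6-(methoxymethoxy)phenol | COCOc1cc(OC)cc(OC)c1O
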